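**Retrosynthetic overview**
1. The 29-membered ring is closed last, not at the amide: a three-component double Stille "stitching" inserts (Z)-Me3SnCH=CHSnMe3 (C19'–C20') between the (E)-vinyl iodide C18' and the (Z)-iodoacrylamide C21', making the (17'E,19'Z,21'Z)-triene and the macrocycle in one step.
2. The bis-iodide comes from intermolecular N-acylation with (Z)-3-iodoacrylic acid, Takai iodo-olefination (C18'), and a Nozaki–Hiyama–Kishi union of the (Z)-vinyl iodide C2' with naphthaldehyde 14, then oxidation to the aryl (Z)-enone.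
3. Chain C2'–C17': (S)-Roche aldehyde 17 is used twice (C3'–C5' and C15'–C17'), with Roush crotylboration (C5', C6'), Stork–Zhao-type iodo-olefination, cross-metathesis, a catalytic vinylogous Mukaiyama aldol (C9', C10'–C13') and a Felkin Mukaiyama aldol (C15').
4. Naphthalene: ring B is annulated onto chloranil by Diels–Alder/double dehydrochlorination, followed by regioselective amination, reductive methylation and ortho-formylation.
5. Ring order: naphthalene ring B first, macrocycle last; the quinone is then unveiled with (NH4)2Ce(NO3)6 and the silyl ethers are removed.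

Conventions: arene atoms are numbered so that C1(O) is next to C2(Cl), N is on C3 and C8 carries the ansa carbonyl; ansa atoms are primed from the aryl ketone C1' to the amide carbonyl C23' (target: 2'Z,4'S,5'S,6'S,7'E,9'S,11'E,15'S,16'S,17'E,19'Z,21'Z). TBS = tert-butyldimethylsilyl, TES = triethylsilyl, Boc = tert-butoxycarbonyl, Piv = pivaloyl.
Assumption: the (S,S)-enantiomer of the binaphthyldiamine-derived bisphosphoramide is taken to direct the dienolate to the Si face of enal 29 (giving 9'S); if the sense proves opposite, the (R,R)-catalyst is used.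
Assumption: compounds 1, 3, 15, 18–20, 28, 30, 44, 47 and 48 are purchased.

**Fragment A (naphthaldehyde 14)**

Step 1
Reactants: 1 3-methylbut-3-en-2-one
Product: 2 3-methyl-2-(trimethylsilyloxy)buta-1,3-diene
Conditions: TMSOTf, Et3N, Et2O, 0 °C
Reagents that add atoms: trimethylsilyl triflate, C[Si](C)(C)OS(=O)(=O)C(F)(F)F
Why: Soft enolisation and O-silylation (silyl enol ether formation) at the acetyl CH3, the only enolisable position, gives the 2-silyloxy diene.

Step 2
Reactants: 3 chloranil; 2 silyloxy diene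
Product: 6 2,3-dichloro-7-hydroxy-6-methylnaphthalene-1,4-dione, via cycloadduct 4 (not isolated), via aryl silyl ether 5 (not isolated)
Conditions: toluene, 90 °C; Et3N, 0 °C; 1 M HCl, THF, rt
Reagents that add atoms: none
Why: Diels–Alder addition of the electron-rich diene to the symmetrical dienophile (no regiochemical issue), then double dehydrochlorination of the two angular C–Cl bonds aromatises ring B directly at the quinone oxidation level, and acid cleaves the aryl silyl ether.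

Step 3
Reactants: 6 dichloroquinone
Product: 7 3-amino-2-chloro-7-hydroxy-6-methylnaphthalene-1,4-dione
Conditions: NH3 (7 M in MeOH), THF, 0 °C → rt; dilute HCl work-up
Reagents that add atoms: ammonia, N
Why: Addition–elimination (vinylogous SNAr) on the 2,3-dichloroquinone, in which the 7-phenoxide is para-conjugated with C4=O and deactivates it, so ammonia adds at C3 (β to the more electrophilic C1=O) and N ends up next to C4=O as in the target.

Step 4
Reactants: 7 aminochloroquinone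
Product: 8 3-amino-2-chloro-6-methyl-1,4-dioxo-1,4-dihydronaphthalen-7-yl pivalate
Conditions: PivCl, Et3N, DMAP (cat.), CH2Cl2, 0 °C
Reagents that add atoms: pivaloyl chloride, CC(C)(C)C(Cl)=O
Why: O-acylation of the acidic phenol (the vinylogous-amide NH2 is not nucleophilic) masks O7 so that only the hydroquinone oxygens are methylated next.

Step 5
Reactants: 8 quinone pivalate
Product: 10 3-amino-2-chloro-1,4-dimethoxy-6-methylnaphthalen-7-yl pivalate, via hydroquinone 9 (not isolated)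
Conditions: Na2S2O4, EtOAc/H2O, rt; then MeI, K2CO3, acetone, 40 °C (argon)
Reagents that add atoms: iodomethane, IC
Why: Dithionite reduction then Williamson O-methylation of the two phenoxides protects the quinone as its dimethyl ether, the neutral doubly ortho-substituted aniline being far less nucleophilic than the phenoxides.

Step 6
Reactants: 10 aminonaphthalene
Product: 11 3-(Boc-amino)-2-chloro-1,4-dimethoxy-6-methylnaphthalen-7-yl pivalate
Conditions: NaN(SiMe3)2 (2.1 equiv), Boc2O, THF, −78 → 0 °C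
Reagents that add atoms: di-tert-butyl dicarbonate, CC(C)(C)OC(=O)OC(=O)OC(C)(C)C
Why: N-acylation of the sodium anilide gives the carbamate that shields the electron-rich aniline from CH2O and from the later oxidations.

Step 7
Reactants: 11 carbamate pivalate
Product: 12 tert-butyl N-(2-chloro-7-hydroxy-1,4-dimethoxy-6-methylnaphthalen-3-yl)carbamate
Conditions: NaOMe, MeOH, 0 °C → rt; aq. NH4Cl
Reagents that add atoms: none
Why: Methanolysis (transesterification) of the aryl ester frees the C7 phenol while the carbamate and methyl ethers are untouched.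

Step 8
Reactants: 12 phenol
Product: 13 tert-butyl N-(2-chloro-8-formyl-7-hydroxy-1,4-dimethoxy-6-methylnaphthalen-3-yl)carbamate
Conditions: MgCl2, Et3N, (CH2O)n, MeCN, 80 °C
Reagents that add atoms: paraformaldehyde (formaldehyde), C=O
Why: Magnesium-phenoxide-directed ortho-formylation (Casiraghi–Skattebøl) can only occur at C8, the single free ortho position, via ortho-hydroxymethylation and hydride transfer to a second formaldehyde.

Step 9
Reactants: 13 salicylaldehyde
Product: 14 tert-butyl N-[7-(TBS-oxy)-2-chloro-8-formyl-1,4-dimethoxy-6-methylnaphthalen-3-yl]carbamate (fragment A)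
Conditions: TBSCl, imidazole, DMAP (cat.), DMF, 40 °C
Reagents that add atoms: tert-butyldimethylsilyl chloride, CC(C)(C)[Si](C)(C)Cl
Why: Phenol silylation gives a group that survives to the final fluoride step, under conditions that do not touch the Boc group.

**Chain (C2'–C17')**

Step 10
Reactants: 15 methyl (S)-3-hydroxy-2-methylpropanoate
Product: 16 methyl (S)-2-methyl-3-(triethylsilyloxy)propanoate
Conditions: TESCl, imidazole, CH2Cl2, 0 °C
Reagents that add atoms: chlorotriethylsilane, CC[Si](CC)(CC)Cl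
Why: Silyl protection of the primary alcohol of the chiral-pool ester, which supplies both C4' and C16'.

Step 11
Reactants: 16 TES ester
Product: 17 (S)-2-methyl-3-(triethylsilyloxy)propanal
Conditions: i-Bu2AlH (1.05 equiv), CH2Cl2, −78 °C; MeOH, aq. KNaC4H4O6
Reagents that add atoms: none
Why: Partial ester reduction, the aluminium hemiacetal being stable at −78 °C and releasing the aldehyde on work-up without epimerisation.

Step 12
Reactants: 18 (E)-but-2-ene; 19 triisopropyl borate; 20 diisopropyl (2R,3R)-tartrate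
Product: 23 (R,R)-tartrate (E)-crotylboronate, via (E)-crotylpotassium 21 (not isolated), via diisopropyl (E)-crotylboronate 22 (not isolated)
Conditions: KOt-Bu, n-BuLi, THF, −78 → −50 °C; 19, −78 °C; 1 M HCl; 20, MgSO4, Et2O
Reagents that add atoms: none
Why: Schlosser metalation gives configurationally stable (E)-crotylpotassium, which is borylated and transesterified with the tartrate (Roush reagent preparation).

Step 13
Reactants: 17 (S)-aldehyde; 23 crotylboronate
Product: 24 (2S,3S,4S)-2,4-dimethyl-1-(triethylsilyloxy)hex-5-en-3-ol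
Conditions: toluene, −78 °C; aq. NaOH work-up
Reagents that add atoms: none
Why: Roush crotylboration through a chair Zimmerman–Traxler transition state, in which the E-crotyl unit gives the 5',6'-anti relationship and the (R,R)-tartrate directs Si-face attack, matched with the Felkin–Anh preference of the (S)-aldehyde (4',5'-syn), setting 5'S and 6'S.

Step 14
Reactants: 24 homoallylic alcohol
Product: 25 (2S,3S,4S)-3-(TBS-oxy)-2,4-dimethyl-1-(triethylsilyloxy)hex-5-ene
Conditions: TBSOTf, 2,6-lutidine, CH2Cl2, −78 → 0 °C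
Reagents that add atoms: tert-butyldimethylsilyl triflate, CC(C)(C)[Si](C)(C)OS(=O)(=O)C(F)(F)F
Why: Silylation of the hindered secondary alcohol with the silyl triflate.

Step 15
Reactants: 25 bis-silyl ether
Product: 26 (2R,3S,4S)-3-(TBS-oxy)-2,4-dimethylhex-5-enal
Conditions: (COCl)2, DMSO, CH2Cl2, −78 → −40 °C; Et3N, → 0 °C
Reagents that add atoms: none
Why: Swern conditions cleave the primary TES ether and oxidise it to the aldehyde in one operation, leaving the secondary TBS ether intact and the α-stereocentre unepimerised at low temperature.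

Step 16
Reactants: 26 aldehyde
Product: 27 (3S,4S,5S,6Z)-4-(TBS-oxy)-7-iodo-3,5-dimethylocta-1,6-diene
Conditions: [Ph3PEt]I, n-BuLi, THF, rt; I2, −78 °C; NaN(SiMe3)2, −20 °C; 26, −78 °C
Reagents that add atoms: ethyltriphenylphosphonium iodide, CC[P+](c1ccccc1)(c1ccccc1)c1ccccc1.[I-]; iodine, [I][I]
Why: Stork–Zhao-type Wittig olefination with the α-iodoethylidene ylide gives the (Z)-trisubstituted vinyl iodide (iodine cis to C4') under kinetic control.

Step 17
Reactants: 27 vinyl iodide diene; 28 (E)-but-2-enal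
Product: 29 (2E,4S,5S,6S,7Z)-5-(TBS-oxy)-8-iodo-4,6-dimethylnona-2,7-dienal
Conditions: second-generation Hoveyda–Grubbs catalyst, RuCl2(H2IMes)(=CH-C6H4-2-Oi-Pr) (5 mol %), 28 (8 equiv), CH2Cl2, 40 °C
Reagents that add atoms: none
Why: Olefin cross-metathesis of the terminal alkene with crotonaldehyde gives the thermodynamic (E)-enal, the hindered trisubstituted iodoalkene being inert.

Step 18
Reactants: 30 ethyl tiglate
Product: 31 tert-butyl[(1-ethoxy-2-methylbuta-1,3-dienyl)oxy]dimethylsilane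
Conditions: LiN(i-Pr)2, THF/DMPU, −78 °C; TBSCl
Reagents that add atoms: tert-butyldimethylsilyl chloride, CC(C)(C)[Si](C)(C)Cl
Why: γ-Deprotonation of the enoate and O-silylation give the silyl dienolate (vinylogous ketene acetal).

Step 19
Reactants: 29 enal; 31 silyl dienolate
Product: 32 ethyl (2E,5S,6E,8S,9S,10S,11Z)-9-(TBS-oxy)-5-hydroxy-12-iodo-2,8,10-trimethyltrideca-2,6,11-trienoate
Conditions: SiCl4 (1.1 equiv), (S,S)-bisphosphoramide (5 mol %), i-Pr2NEt (10 mol %), CH2Cl2, −78 °C; aq. KF/NaHCO3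
Reagents that add atoms: none
Why: Lewis-base-activated SiCl4 vinylogous Mukaiyama aldol, γ-selective and giving the (E)-enoate, in which the chiral phosphoramide-bound trichlorosilyl cation shields the Re face of the enal so that Si-face attack sets 9'S under catalyst control.

Step 20
Reactants: 32 allylic alcohol
Product: 33 ethyl 5,9-bis(TBS-oxy) trienoate
Conditions: TBSOTf, 2,6-lutidine, CH2Cl2, −78 °C
Reagents that add atoms: tert-butyldimethylsilyl triflate, CC(C)(C)[Si](C)(C)OS(=O)(=O)C(F)(F)F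
Why: Silylation of the C9' carbinol.

Step 21
Reactants: 33 ester
Product: 35 (3E,6S,7E,9S,10S,11S,12Z)-6,10-bis(TBS-oxy)-13-iodo-3,9,11-trimethyltetradeca-3,7,12-trien-2-one, via Weinreb amide 34 (not isolated)
Conditions: MeNHOMe·HCl (1.5 equiv), i-PrMgCl (3.0 equiv), THF, −20 °C; MeMgBr, −20 → 0 °C; aq. NH4Cl
Reagents that add atoms: methylmagnesium bromide, C[Mg]Br
Why: The magnesium amide converts the ester into the Weinreb amide, whose chelated tetrahedral adduct with the Grignard reagent collapses only on work-up, giving the methyl ketone (Weinreb ketone synthesis) without over-addition.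

Step 22
Reactants: 35 methyl ketone; 17 (S)-aldehyde
Product: 37 C2'–C17' ketol (15'S,16'S), via silyl enol ether 36 (not isolated)
Conditions: LiN(SiMe3)2, Me3SiCl, THF, −78 °C; then 17, BF3·OEt2, CH2Cl2, −78 °C; aq. NaHCO3
Reagents that add atoms: none
Why: Kinetic enol silane formation at the methyl group, then a BF3-mediated Mukaiyama aldol through an open transition state in which Felkin–Anh attack on the (S)-aldehyde gives the 15'S carbinol syn to the C16' methyl (expected about 6:1, minor isomer removed by chromatography).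

Step 23
Reactants: 37 ketol
Product: 38 15'-O-TBS ether of the C2'–C17' chain
Conditions: TBSOTf, 2,6-lutidine, CH2Cl2, −78 °C
Reagents that add atoms: tert-butyldimethylsilyl triflate, CC(C)(C)[Si](C)(C)OS(=O)(=O)C(F)(F)F
Why: Low-temperature silylation caps the β-hydroxy ketone before it can eliminate or undergo retro-aldol cleavage.

Step 24
Reactants: 38 TES ether
Product: 39 C2'–C17' primary alcohol
Conditions: HF·pyridine, pyridine, THF, 0 °C
Reagents that add atoms: none
Why: Buffered HF cleaves the primary TES ether selectively, the three secondary TBS ethers being far slower.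

**Assembly and ring closure**

Step 25
Reactants: 39 vinyl iodide alcohol; 14 naphthaldehyde (1.3 equiv)
Product: 40 C1' carbinol (both epimers)
Conditions: CrCl2 (8 equiv), NiCl2 (2 mol %), DMSO, rt
Reagents that add atoms: none
Why: Nozaki–Hiyama–Kishi coupling, in which zerovalent nickel inserts into the C–I bond with retention of the Z geometry, transmetalation gives a vinylchromium that adds only to the aldehyde (ketone, enone, carbamate and free OH tolerated), and the new C1' centre is removed in the next step.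

Step 26
Reactants: 40 diol
Product: 41 C1' ketone C17' aldehyde
Conditions: Dess–Martin periodinane (3 equiv), NaHCO3, CH2Cl2, 0 °C → rt
Reagents that add atoms: none
Why: Dess–Martin oxidation converts both alcohols at once, giving the aryl (Z)-enone from either C1' epimer and the C17' aldehyde under buffered conditions that do not epimerise C16'.

Step 27
Reactants: 41 keto aldehyde
Product: 42 (17'E)-18'-iodo alkene
Conditions: CrCl2, CHI3, THF/1,4-dioxane, 0 °C → rt
Reagents that add atoms: iodoform, IC(I)I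
Why: Takai olefination, the geminal dichromium species from CHI3 adding only to the aldehyde and eliminating to the (E)-vinyl iodide while both ketones are untouched.

Step 28
Reactants: 42 Boc carbamate
Product: 43 C3 aniline
Conditions: TMSOTf, 2,6-lutidine, CH2Cl2, 0 °C; MeOH
Reagents that add atoms: none
Why: Silyl-triflate-mediated Boc cleavage via the silyl carbamate is non-protic and leaves the TBS ethers, enones and vinyl iodide intact.

Step 29
Reactants: 43 aniline; 44 (Z)-3-iodoacrylic acid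
Product: 46 bis-iodide (Z)-3-iodoacrylamide, via (Z)-3-iodoacryloyl chloride 45 (not isolated)
Conditions: 44, 1-chloro-N,N,2-trimethylprop-1-en-1-amine, CH2Cl2, 0 °C; then 43, 2,6-lutidine, 0 °C → rt
Reagents that add atoms: none
Why: The acid chloride is formed under neutral conditions (Ghosez chloroenamine), which preserves the Z geometry, and acylates the hindered aniline intermolecularly (amide formation).

Step 30
Reactants: 47 acetylene; 48 hexamethylditin
Product: 49 (Z)-1,2-bis(trimethylstannyl)ethene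
Conditions: Pd(PPh3)4 (1 mol %), 1,4-dioxane, 60 °C
Reagents that add atoms: none
Why: Palladium-catalysed syn-distannylation of the alkyne gives only the Z isomer.

Step 31
Reactants: 46 bis-iodide; 49 (Z)-distannane
Product: 50 protected macrocycle (1,4-dimethoxy, tetrakis-TBS)
Conditions: PdCl2(MeCN)2 (20 mol %), i-Pr2NEt, DMF/THF 1:1, 1 mM, rt, dark; 49 (1.1 equiv) added over 12 h
Reagents that add atoms: none
Why: Two successive Stille couplings (first at the more reactive iodoacrylamide, then intramolecularly at the C18' iodide under high dilution) stitch in C19'=C20' with retention at all three alkenes, closing the 29-membered ring and creating the (17'E,19'Z,21'Z)-triene.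

Step 32
Reactants: 50 dimethoxynaphthalene macrocycle
Product: 51 tetrakis-TBS quinone
Conditions: (NH4)2Ce(NO3)6 (2.5 equiv), MeCN/H2O 4:1, 0 °C, 10 min
Reagents that add atoms: water, O
Why: Oxidative demethylation by tetravalent cerium, in which the amido-1,4-dimethoxyarene is the most easily oxidised site, water adds at the two ipso carbons and methanol is lost to give the 1,4-quinone.

Step 33
Reactants: 51 silylated quinone
Product: 52 target (CNP0257532.2)
Conditions: HF·pyridine, pyridine, THF, 0 °C → rt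
Reagents that add atoms: none
Why: Buffered fluoride-mediated global desilylation removes the three alkyl TBS ethers and the aryl TBS ether without dehydrating the β-hydroxy enone or isomerising the triene.

**Compound list**
1 | 3-methylbut-3-en-2-one | CC(=O)C(C)=C | starting material
2 | 3-methyl-2-(trimethylsilyloxy)buta-1,3-diene | C=C(O[Si](C)(C)C)C(C)=C | intermediate
3 | chloranil (2,3,5,6-tetrachlorocyclohexa-2,5-diene-1,4-dione) | O=C1C(Cl)=C(Cl)C(=O)C(Cl)=C1Cl | starting material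
4 | cis-2,3,4a,8a-tetrachloro-6-methyl-7-(trimethylsilyloxy)-4a,5,8,8a-tetrahydronaphthalene-1,4-dione (racemic, one enantiomer drawn) | O=C1C(Cl)=C(Cl)C(=O)[C@]2(Cl)CC(C)=C(O[Si](C)(C)C)C[C@]12Cl | intermediate (not isolated)
5 | 2,3-dichloro-6-methyl-7-(trimethylsilyloxy)naphthalene-1,4-dione | O=C1C(Cl)=C(Cl)C(=O)c2cc(C)c(O[Si](C)(C)C)cc12 | intermediate (not isolated)
6 | 2,3-dichloro-7-hydroxy-6-methylnaphthalene-1,4-dione | O=C1C(Cl)=C(Cl)C(=O)c2cc(C)c(O)cc12 | intermediate
7 | 3-amino-2-chloro-7-hydroxy-6-methylnaphthalene-1,4-dione | NC1=C(Cl)C(=O)c2cc(O)c(C)cc2C1=O | intermediate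
8 | 3-amino-2-chloro-6-methyl-1,4-dioxo-1,4-dihydronaphthalen-7-yl pivalate | NC1=C(Cl)C(=O)c2cc(OC(=O)C(C)(C)C)c(C)cc2C1=O | intermediate
9 | 3-amino-2-chloro-1,4-dihydroxy-6-methylnaphthalen-7-yl pivalate | Nc1c(Cl)c(O)c2cc(OC(=O)C(C)(C)C)c(C)cc2c1O | intermediate (not isolated)
10 | 3-amino-2-chloro-1,4-dimethoxy-6-methylnaphthalen-7-yl pivalate | Nc1c(Cl)c(OC)c2cc(OC(=O)C(C)(C)C)c(C)cc2c1OC | intermediate
11 | 3-(Boc-amino)-2-chloro-1,4-dimethoxy-6-methylnaphthalen-7-yl pivalate | CC(C)(C)OC(=O)Nc1c(Cl)c(OC)c2cc(OC(=O)C(C)(C)C)c(C)cc2c1OC | intermediate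
12 | tert-butyl N-(2-chloro-7-hydroxy-1,4-dimethoxy-6-methylnaphthalen-3-yl)carbamate | CC(C)(C)OC(=O)Nc1c(Cl)c(OC)c2cc(O)c(C)cc2c1OC | intermediate
13 | tert-butyl N-(2-chloro-8-formyl-7-hydroxy-1,4-dimethoxy-6-methylnaphthalen-3-yl)carbamate | CC(C)(C)OC(=O)Nc1c(Cl)c(OC)c2c(C=O)c(O)c(C)cc2c1OC | intermediate
14 | tert-butyl N-[7-(TBS-oxy)-2-chloro-8-formyl-1,4-dimethoxy-6-methylnaphthalen-3-yl]carbamate (fragment A) | CC(C)(C)OC(=O)Nc1c(Cl)c(OC)c2c(C=O)c(O[Si](C)(C)C(C)(C)C)c(C)cc2c1OC | intermediate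
15 | methyl (S)-3-hydroxy-2-methylpropanoate ((S)-Roche ester) | OC[C@H](C)C(=O)OC | starting material
16 | methyl (S)-2-methyl-3-(triethylsilyloxy)propanoate | CC[Si](CC)(CC)OC[C@H](C)C(=O)OC | intermediate
17 | (S)-2-methyl-3-(triethylsilyloxy)propanal | CC[Si](CC)(CC)OC[C@H](C)C=O | intermediate
18 | (E)-but-2-ene | C/C=C/C | starting material
19 | triisopropyl borate | CC(C)OB(OC(C)C)OC(C)C | starting material
20 | diisopropyl (2R,3R)-tartrate | CC(C)OC(=O)[C@H](O)[C@@H](O)C(=O)OC(C)C | starting material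
21 | (E)-but-2-enylpotassium | C/C=C/C[K] | intermediate (not isolated)
22 | diisopropyl (E)-but-2-enylboronate | C/C=C/CB(OC(C)C)OC(C)C | intermediate (not isolated)
23 | diisopropyl (4R,5R)-2-[(E)-but-2-enyl]-1,3,2-dioxaborolane-4,5-dicarboxylate | CC(C)OC(=O)[C@@H]1OB(C/C=C/C)O[C@H]1C(=O)OC(C)C | intermediate
24 | (2S,3S,4S)-2,4-dimethyl-1-(triethylsilyloxy)hex-5-en-3-ol (ansa C3'–C8') | CC[Si](CC)(CC)OC[C@H](C)[C@@H](O)[C@@H](C)C=C | intermediate
25 | (2S,3S,4S)-3-(TBS-oxy)-2,4-dimethyl-1-(triethylsilyloxy)hex-5-ene | CC[Si](CC)(CC)OC[C@H](C)[C@@H](O[Si](C)(C)C(C)(C)C)[C@@H](C)C=C | intermediate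
26 | (2R,3S,4S)-3-(TBS-oxy)-2,4-dimethylhex-5-enal | O=C[C@H](C)[C@@H](O[Si](C)(C)C(C)(C)C)[C@@H](C)C=C | intermediate
27 | (3S,4S,5S,6Z)-4-(TBS-oxy)-7-iodo-3,5-dimethylocta-1,6-diene | C/C(I)=C/[C@H](C)[C@@H](O[Si](C)(C)C(C)(C)C)[C@@H](C)C=C | intermediate
28 | (E)-but-2-enal | C/C=C/C=O | starting material
29 | (2E,4S,5S,6S,7Z)-5-(TBS-oxy)-8-iodo-4,6-dimethylnona-2,7-dienal | C/C(I)=C/[C@H](C)[C@@H](O[Si](C)(C)C(C)(C)C)[C@@H](C)/C=C/C=O | intermediate
30 | ethyl (E)-2-methylbut-2-enoate (ethyl tiglate) | C/C=C(\C)C(=O)OCC | starting material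
31 | tert-butyl[(1-ethoxy-2-methylbuta-1,3-dienyl)oxy]dimethylsilane (ketene-acetal geometry immaterial) | C=CC(C)=C(OCC)O[Si](C)(C)C(C)(C)C | intermediate
32 | ethyl (2E,5S,6E,8S,9S,10S,11Z)-9-(TBS-oxy)-5-hydroxy-12-iodo-2,8,10-trimethyltrideca-2,6,11-trienoate (ansa C2'–C13') | C/C(I)=C/[C@H](C)[C@@H](O[Si](C)(C)C(C)(C)C)[C@@H](C)/C=C/[C@@H](O)C/C=C(\C)C(=O)OCC | intermediate
33 | ethyl (2E,5S,6E,8S,9S,10S,11Z)-5,9-bis(TBS-oxy)-12-iodo-2,8,10-trimethyltrideca-2,6,11-trienoate | C/C(I)=C/[C@H](C)[C@@H](O[Si](C)(C)C(C)(C)C)[C@@H](C)/C=C/[C@@H](O[Si](C)(C)C(C)(C)C)C/C=C(\C)C(=O)OCC | intermediate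
34 | N-methoxy-N-methyl amide corresponding to ester 33 (same stereochemistry) | C/C(I)=C/[C@H](C)[C@@H](O[Si](C)(C)C(C)(C)C)[C@@H](C)/C=C/[C@@H](O[Si](C)(C)C(C)(C)C)C/C=C(\C)C(=O)N(C)OC | intermediate (not isolated)
35 | (3E,6S,7E,9S,10S,11S,12Z)-6,10-bis(TBS-oxy)-13-iodo-3,9,11-trimethyltetradeca-3,7,12-trien-2-one (ansa C2'–C14') | C/C(I)=C/[C@H](C)[C@@H](O[Si](C)(C)C(C)(C)C)[C@@H](C)/C=C/[C@@H](O[Si](C)(C)C(C)(C)C)C/C=C(\C)C(C)=O | intermediate
36 | trimethylsilyl enol ether of 35 at the methyl carbon (2-silyloxy-1,3-diene) | C/C(I)=C/[C@H](C)[C@@H](O[Si](C)(C)C(C)(C)C)[C@@H](C)/C=C/[C@@H](O[Si](C)(C)C(C)(C)C)C/C=C(\C)C(=C)O[Si](C)(C)C | intermediate (not isolated)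
37 | ansa C2'–C17' ketol: 2'-iodo-2'-ene (Z), 7'E, 11'E, 13'-ketone, methyls on 2',4',6',12',16', OTBS on 5' and 9', OH on 15', OTES on 17'; 4'S,5'S,6'S,9'S,15'S,16'S | C/C(I)=C/[C@H](C)[C@@H](O[Si](C)(C)C(C)(C)C)[C@@H](C)/C=C/[C@@H](O[Si](C)(C)C(C)(C)C)C/C=C(\C)C(=O)C[C@H](O)[C@@H](C)CO[Si](CC)(CC)CC | intermediate
38 | 15'-O-TBS ether of 37 (5',9',15'-tris-OTBS, 17'-OTES) | C/C(I)=C/[C@H](C)[C@@H](O[Si](C)(C)C(C)(C)C)[C@@H](C)/C=C/[C@@H](O[Si](C)(C)C(C)(C)C)C/C=C(\C)C(=O)C[C@H](O[Si](C)(C)C(C)(C)C)[C@@H](C)CO[Si](CC)(CC)CC | intermediate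
39 | 17'-alcohol of 38 (5',9',15'-tris-OTBS, free 17'-OH, 2'-iodide) | C/C(I)=C/[C@H](C)[C@@H](O[Si](C)(C)C(C)(C)C)[C@@H](C)/C=C/[C@@H](O[Si](C)(C)C(C)(C)C)C/C=C(\C)C(=O)C[C@H](O[Si](C)(C)C(C)(C)C)[C@@H](C)CO | intermediate
40 | arene C8 joined to C1' carbinol (both C1' epimers): 1,4-dimethoxy-2-chloro-3-NHBoc-6-methyl-7-OTBS naphthalene bearing the C1'–C17' chain (2'Z, 7'E, 11'E, 13'-ketone, 5',9',15'-tris-OTBS, 17'-OH) | C/C(=C/[C@H](C)[C@@H](O[Si](C)(C)C(C)(C)C)[C@@H](C)/C=C/[C@@H](O[Si](C)(C)C(C)(C)C)C/C=C(\C)C(=O)C[C@H](O[Si](C)(C)C(C)(C)C)[C@@H](C)CO)C(O)c1c(O[Si](C)(C)C(C)(C)C)c(C)cc2c(OC)c(NC(=O)OC(C)(C)C)c(Cl)c(OC)c12 | intermediate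
41 | C1' aryl (Z)-enone with C17' aldehyde (16'R by CIP, same spatial arrangement) | C/C(=C/[C@H](C)[C@@H](O[Si](C)(C)C(C)(C)C)[C@@H](C)/C=C/[C@@H](O[Si](C)(C)C(C)(C)C)C/C=C(\C)C(=O)C[C@H](O[Si](C)(C)C(C)(C)C)[C@@H](C)C=O)C(=O)c1c(O[Si](C)(C)C(C)(C)C)c(C)cc2c(OC)c(NC(=O)OC(C)(C)C)c(Cl)c(OC)c12 | intermediate
42 | (17'E)-18'-iodo alkene, C1' aryl (Z)-enone, N-Boc | C/C(=C/[C@H](C)[C@@H](O[Si](C)(C)C(C)(C)C)[C@@H](C)/C=C/[C@@H](O[Si](C)(C)C(C)(C)C)C/C=C(\C)C(=O)C[C@H](O[Si](C)(C)C(C)(C)C)[C@@H](C)/C=C/I)C(=O)c1c(O[Si](C)(C)C(C)(C)C)c(C)cc2c(OC)c(NC(=O)OC(C)(C)C)c(Cl)c(OC)c12 | intermediate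
43 | free C3 aniline of 42 | C/C(=C/[C@H](C)[C@@H](O[Si](C)(C)C(C)(C)C)[C@@H](C)/C=C/[C@@H](O[Si](C)(C)C(C)(C)C)C/C=C(\C)C(=O)C[C@H](O[Si](C)(C)C(C)(C)C)[C@@H](C)/C=C/I)C(=O)c1c(O[Si](C)(C)C(C)(C)C)c(C)cc2c(OC)c(N)c(Cl)c(OC)c12 | intermediate
44 | (Z)-3-iodoprop-2-enoic acid | OC(=O)/C=C\I | starting material
45 | (Z)-3-iodoprop-2-enoyl chloride | ClC(=O)/C=C\I | intermediate (not isolated)
46 | bis-iodide: N-[(Z)-3-iodoacryloyl] derivative of 43 (18'E-iodide and 21'Z-iodide) | C/C(=C/[C@H](C)[C@@H](O[Si](C)(C)C(C)(C)C)[C@@H](C)/C=C/[C@@H](O[Si](C)(C)C(C)(C)C)C/C=C(\C)C(=O)C[C@H](O[Si](C)(C)C(C)(C)C)[C@@H](C)/C=C/I)C(=O)c1c(O[Si](C)(C)C(C)(C)C)c(C)cc2c(OC)c(NC(=O)/C=C\I)c(Cl)c(OC)c12 | intermediate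
47 | acetylene | C#C | starting material
48 | hexamethylditin | C[Sn](C)(C)[Sn](C)(C)C | starting material
49 | (Z)-1,2-bis(trimethylstannyl)ethene | C[Sn](C)(C)/C=C\[Sn](C)(C)C | intermediate
50 | protected macrolactam: target skeleton with 1,4-dimethoxynaphthalene in place of the quinone and TBS on O5', O9', O15' and O7 | C/C1=C/[C@H](C)[C@@H](O[Si](C)(C)C(C)(C)C)[C@@H](C)/C=C/[C@@H](O[Si](C)(C)C(C)(C)C)C/C=C(\C)C(=O)C[C@H](O[Si](C)(C)C(C)(C)C)[C@@H](C)/C=C/C=C\C=C/C(=O)Nc2c(Cl)c(OC)c3c(cc(C)c(O[Si](C)(C)C(C)(C)C)c3C1=O)c2OC | intermediate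
51 | tetrakis-TBS ether of the target (1,4-naphthoquinone restored) | C/C1=C/[C@H](C)[C@@H](O[Si](C)(C)C(C)(C)C)[C@@H](C)/C=C/[C@@H](O[Si](C)(C)C(C)(C)C)C/C=C(\C)C(=O)C[C@H](O[Si](C)(C)C(C)(C)C)[C@@H](C)/C=C/C=C\C=C/C(=O)NC2=C(Cl)C(=O)c3c(cc(C)c(O[Si](C)(C)C(C)(C)C)c3C1=O)C2=O | intermediate
52 | CNP0257532.2 (2'Z,4'S,5'S,6'S,7'E,9'S,11'E,15'S,16'S,17'E,19'Z,21'Z) | C/C1=C/[C@H](C)[C@@H](O)[C@@H](C)/C=C/[C@@H](O)C/C=C(\C)C(=O)C[C@H](O)[C@@H](C)/C=C/C=C\C=C/C(=O)NC2=C(Cl)C(=O)c3c(cc(C)c(O)c3C1=O)C2=O | target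

**Totals**
Total step count: 33. Longest linear sequence: 21 steps (15 → 52 through steps 10, 11, 13–17, 19–29, 31–33).

**Three steps most likely to fail, each with a fallback**

Step 31 (double Stille stitching). Risks are oligomerisation, double intermolecular coupling, and loss of Z geometry at C19' or C21'. The fallback moves the ring closure from C–C to the amide bond; it sets out from 42 (with 44 and 49) and comes back at 50. Mono-Stille coupling of 44 with excess 49 (PdCl2(MeCN)2, DMF) gives (2Z,4Z)-5-(trimethylstannyl)penta-2,4-dienoic acid F1. Intermolecular Stille coupling of F1 with the C18' iodide of 42 gives the N-Boc trienoic seco acid F2. TMSOTf/2,6-lutidine then MeOH gives the amino acid F3. Macrolactamisation of F3 (2-chloro-1-methylpyridinium iodide, i-Pr2NEt, CH2Cl2, 1 mM) gives 50.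

Step 25 (Nozaki–Hiyama–Kishi coupling). The aldehyde is flanked by the C7 silyl ether and the peri methoxy group, and the vinyl iodide is trisubstituted. The fallback replaces aldehyde addition by acyl cross-coupling; it sets out from 14 and 38 and comes back at 41. Oxidation of 14 (NaClO2, NaH2PO4, 2-methylbut-2-ene) gives the 8-naphthoic acid F4, which 1-chloro-N,N,2-trimethylprop-1-en-1-amine converts into the acid chloride F5. Stannylation of 38 (Me3SnSnMe3, Pd(PPh3)4) gives the (Z)-2'-trimethylstannyl alkene F6. Stille acylation of F6 with F5 (Pd2(dba)3, tri(2-furyl)phosphine, THF, 50 °C) gives directly the aryl (Z)-enone 17'-TES ether F7. HF·pyridine gives the keto alcohol F8, and Dess–Martin oxidation of F8 gives 41.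

Step 2 (chloranil Diels–Alder/aromatisation). Chloranil is a sluggish dienophile and may oxidise the silyl enol ether instead. The fallback uses an unhindered dienophile and a separate dehydrogenation; it sets out from 2 and comes back at 5. Diels–Alder reaction of 2 with purchased 2,3-dichloro-1,4-benzoquinone (O=C1C=CC(=O)C(Cl)=C1Cl) at its unsubstituted double bond (CH2Cl2, rt) gives the cis-4a,5,8,8a-tetrahydro adduct F9. Et3N enolises it to the 5,8-dihydronaphthalene-1,4-diol F10. DDQ (2 equiv) dehydrogenates F10 to 5, which the acid work-up of step 2 converts into 6.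

Further compounds
F1 | step 31 | (2Z,4Z)-5-(trimethylstannyl)penta-2,4-dienoic acid | OC(=O)/C=C\C=C/[Sn](C)(C)C
F2 | step 31 | N-Boc seco acid: 42 with the C18' iodide replaced by the (19'Z,21'Z)-dienoic acid terminus | C/C(=C/[C@H](C)[C@@H](O[Si](C)(C)C(C)(C)C)[C@@H](C)/C=C/[C@@H](O[Si](C)(C)C(C)(C)C)C/C=C(\C)C(=O)C[C@H](O[Si](C)(C)C(C)(C)C)[C@@H](C)/C=C/C=C\C=C/C(O)=O)C(=O)c1c(O[Si](C)(C)C(C)(C)C)c(C)cc2c(OC)c(NC(=O)OC(C)(C)C)c(Cl)c(OC)c12
F3 | step 31 | amino seco acid (F2 without Boc) | C/C(=C/[C@H](C)[C@@H](O[Si](C)(C)C(C)(C)C)[C@@H](C)/C=C/[C@@H](O[Si](C)(C)C(C)(C)C)C/C=C(\C)C(=O)C[C@H](O[Si](C)(C)C(C)(C)C)[C@@H](C)/C=C/C=C\C=C/C(O)=O)C(=O)c1c(O[Si](C)(C)C(C)(C)C)c(C)cc2c(OC)c(N)c(Cl)c(OC)c12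
F4 | step 25 | 3-(Boc-amino)-7-(TBS-oxy)-2-chloro-1,4-dimethoxy-6-methylnaphthalene-8-carboxylic acid | CC(C)(C)OC(=O)Nc1c(Cl)c(OC)c2c(C(O)=O)c(O[Si](C)(C)C(C)(C)C)c(C)cc2c1OC
F5 | step 25 | the corresponding 8-carbonyl chloride | CC(C)(C)OC(=O)Nc1c(Cl)c(OC)c2c(C(Cl)=O)c(O[Si](C)(C)C(C)(C)C)c(C)cc2c1OC
F6 | step 25 | (Z)-2'-trimethylstannyl analogue of 38 | C/C(=C/[C@H](C)[C@@H](O[Si](C)(C)C(C)(C)C)[C@@H](C)/C=C/[C@@H](O[Si](C)(C)C(C)(C)C)C/C=C(\C)C(=O)C[C@H](O[Si](C)(C)C(C)(C)C)[C@@H](C)CO[Si](CC)(CC)CC)[Sn](C)(C)C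
F7 | step 25 | C1' aryl (Z)-enone with 17'-OTES | C/C(=C/[C@H](C)[C@@H](O[Si](C)(C)C(C)(C)C)[C@@H](C)/C=C/[C@@H](O[Si](C)(C)C(C)(C)C)C/C=C(\C)C(=O)C[C@H](O[Si](C)(C)C(C)(C)C)[C@@H](C)CO[Si](CC)(CC)CC)C(=O)c1c(O[Si](C)(C)C(C)(C)C)c(C)cc2c(OC)c(NC(=O)OC(C)(C)C)c(Cl)c(OC)c12
F8 | step 25 | C1' aryl (Z)-enone with free 17'-OH | C/C(=C/[C@H](C)[C@@H](O[Si](C)(C)C(C)(C)C)[C@@H](C)/C=C/[C@@H](O[Si](C)(C)C(C)(C)C)C/C=C(\C)C(=O)C[C@H](O[Si](C)(C)C(C)(C)C)[C@@H](C)CO)C(=O)c1c(O[Si](C)(C)C(C)(C)C)c(C)cc2c(OC)c(NC(=O)OC(C)(C)C)c(Cl)c(OC)c12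
F9 | step 2 | cis-2,3-dichloro-6-methyl-7-(trimethylsilyloxy)-4a,5,8,8a-tetrahydronaphthalene-1,4-dione (racemic, one enantiomer drawn) | O=C1C(Cl)=C(Cl)C(=O)[C@@H]2CC(C)=C(O[Si](C)(C)C)C[C@H]12
F10 | step 2 | 2,3-dichloro-6-methyl-7-(trimethylsilyloxy)-5,8-dihydronaphthalene-1,4-diol | Oc1c(Cl)c(Cl)c(O)c2c1CC(C)=C(O[Si](C)(C)C)C2
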